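It was decided to read one number from the two earlier runs before any forecast for violet, green and amber was accepted.

the same everywhere: electrophile 0.10 M

| flask | nucleophile | remark | time |
|---|---|---|---|
| south-west | 0.11 M | run made earlier |  |
| north-west | 0.39 M | run made earlier |  |
| violet | 0.0800 M |  | 2.5 d |
| green | 0.160 M |  | 2.5 d |
| amber | 0.320 M |  | 2.5 d |

- south-west (time / h: electrophile / %, target / %): 2.50: 87.7, 10.9; 6.00: 76.5, 15.7; 12.0: 66.4, 19.1; 20.0: 61.5, 19.4; 25.0: 59.3, 19.4; 30.0: 58.3, 20.1; 40.0: 57.3, 20.1
- north-west (time / h: electrophile / %, target / %): 3.00: 57.2, 19.7; 5.00: 42.9, 18.2; 8.00: 29.9, 14.4; 12.0: 19.8, 10.5; 20.0: 10.3, 6.3; 30.0: 5.5, 3.6; 40.0: 2.7, 1.9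

(scatter of a reading: 0.3 percentage points)

- part of the electrophile that has reacted at the end, violet
- part of the electrophile that has reacted at the end, green
- part of the electrophile that has reacted at the end, amber
- what raising the concentration of nucleophile from its lowest to its highest value here does to the part of the electrophile that has reacted (changes below 5 percentage points count as none) (it falls / it rises / no change)

The first chemist reported that south-west, after 40.0 h, held 57.3% electrophile and 20.1% target, while north-west, after 3.00 h, held 57.2% and 19.7%. She noted that the target readings differ by 0.4 percentage points against a scatter of 0.3 points per reading, although the nucleophile charges differ by a factor of 3.55.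

The second chemist answered that this was expected from the steps. Target is made at a[N]E and used at b[N]T, where E and T are the fractions of electrophile and target, [N] is the free nucleophile, and a and b are the two rate constants. Dividing one rate by the other removes [N] and time, and gives the curve T = (E^s − E)/(1 − s). Here s = b/a is the selectivity factor. Making equals using at the top of the curve, where s = E/T. Target in north-west falls after its first reading and in south-west levels off near the same electrophile, so he took that north-west reading as the top, which gives, as a value read from scattered readings, s = 2.90.

The first chemist added the nucleophile budget, 3(1 − E) − T equivalents of nucleophile spent per electrophile charged. South-west's last readings give 1.08 against 1.10 charged.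

The forecast was then entered: 32.7% for violet, 58.8% for green, 94.5% for amber, and on the trend, it rises. Its author argued that “each electrophile consumed costs two nucleophile, one to react and one to trap the acid”.

The flasks gave 33.3% for violet, 59.1% for green and 94.7% for amber, and from the lowest nucleophile charge to the highest the reacted part changed by 61 points: it rises.

    electrophile + nucleophile → acid set free + target (k = 0.00935 L mol⁻¹ min⁻¹)
    nucleophile + acid set free ⇌ protonated nucleophile, settled at all times (K = 59000 L mol⁻¹)
    nucleophile + target → over-reaction product (k = 0.0264 L mol⁻¹ min⁻¹)
    nucleophile + acid set free ⇌ idle adduct, settled at all times (K = 25.0 L mol⁻¹)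

Amber at 2.50 d held 5.34% electrophile, for which the curve with s = 2.90 gives 2.80% target, and the flask held 2.91%. The neighbouring flask is amber read earlier, at 25 h, with 85.5% of its electrophile reacted and 15% still there. The same curve gives 7.43% target for that electrophile, and the neighbouring flask held 7.72%.

(The numbers in the tables are calculated on assumed constants; scatter was added.)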